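A small charge shows the substrate's clock most plainly, so I began with Sunday's run and counted lifetimes.

| setting | Thursday's | Sunday's | Monday's | summer | autumn |
|---|---|---|---|---|---|
| substrate | 0.050 M | 0.025 M | 0.10 M | 0.050 M | 0.050 M |
| remark | run made earlier | run made earlier | run made earlier | a closed flask charged with all of it at once and left for 12 min | one stirred flow tank at steady state, fed with the mixture as stated, mean residence time 12 min |
| time |  |  |  | 12 min |  |

| run | time / min | product / % | substrate / % |
|---|---|---|---|
| Thursday's | 2.50 | 38 | 44 |
| Thursday's | 5.00 | 63 | 25 |
| Thursday's | 8.00 | 81 | 10 |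
| Thursday's | 10.0 | 89 | 6 |
| Thursday's | 12.0 | 94 | 5 |
| Sunday's | 1.00 | 24 | 61 |
| Sunday's | 2.00 | 41 | 40 |
| Sunday's | 3.00 | 56 | 28 |
| Sunday's | 6.00 | 82 | 9 |
| Sunday's | 12.0 | 98 | 1 |
| Monday's | 1.00 | 8 | 74 |
| Monday's | 2.00 | 19 | 61 |
| Monday's | 3.00 | 31 | 54 |
| Monday's | 6.00 | 52 | 32 |
| Monday's | 12.0 | 86 | 12 |

(each reading ± 1.5 percentage points)

- the stated concentrations are those of everything mixed, before any reaction; amounts are the same in each set-up
- the earlier runs were made in a closed, stirred flask

1. the set-up with the highest amount of product at the outlet or at the end, in percent of the substrate put in ("none" if the first two lie within 2 percentage points) (summer / autumn / none)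
2. amount of product at the outlet or at the end, in percent of the substrate put in, summer
3. amount of product at the outlet or at the end, in percent of the substrate put in, autumn

The bench rule treats the substrate as pseudo-first-order: one constant at any charge, and a vessel is judged by how many lifetimes it holds. Between 2.00 min and 3.00 min, Sunday's flask gained 15 percentage points of product, with 34.0 % of substrate present on average, at c(substrate) near 0.00850 M. Over the same minutes I read the constant for Monday's flask as well:

k, Sunday = 0.441 min⁻¹
k, Monday = 0.209 min⁻¹

Monday's charge is 4.00 times Sunday's, and Sunday's constant read twice Monday's, so the rule broke across that range. I therefore took the constant from Sunday's low concentration for autumn's tank, which runs at its outlet composition.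

My carried quantity was N, the lifetimes toward product held in the tank, residence time times that constant:

N = 5.29

In the tank, product equals N times substrate. Sunday's readings at 2.00 min also left a missing share of 0.475 of the substrate then present, and I kept that ratio:

product = N/(1 + N + g) = 78.2 %
c(substrate) = 0.00739 M

Summer repeats Thursday's run, which read 94 % at 12.0 min, more than my tank figure.

The forecast gave 94 % for summer and 68 % for autumn, lower than my tank figure, and chose summer: “Summer wins clearly”.

Summer gave 95.4 % and autumn 78.5 %, so summer came out ahead.

    substrate → product, rate k1*[substrate]/(1 + ([substrate]/sat1)) (24.4 mM, k = 0.00904 s⁻¹)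
    substrate ⇌ dormant form (K = 0.370, k = 0.00565 s⁻¹)

Autumn's tank held 16.0 % of substrate at the outlet, 0.00801 M throughout, so product over substrate counts 4.91 lifetimes against my 5.29. Summer's flask ended with 2.96 % of substrate and 4.6 points of the charge not yet product. Left 120 min, which at my constant counts 52.9 lifetimes, summer's flask reached 100 %.

The data were computed for substances that don't exist; scatter was added.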